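**Retrosynthetic overview**

- The target is a single 25-membered lactone ring (24 ring carbons and one ring oxygen, no stereocentre). With C1 as the carbonyl carbon and C24 as the OCH2 carbon, the C12–C13 bond lies opposite the ester and divides the carbons into two equal C12 halves, C1–C12 and C13–C24; the strategy rests on this symmetry.
- The target is traced back by exhaustive hydrogenation to tetracosa-11,13-diyn-24-olide, whose C12–C13 bond is made by intramolecular oxidative coupling of the two terminal alkynes of dodec-11-yn-1-yl dodec-11-ynoate with Cu(OAc)2.
- The diyne ester comes from esterification of dodec-11-yn-1-ol with dodec-11-ynoic acid, and the acid comes from the same alkynol by Jones oxidation.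
- The alkynol comes from 10-bromodecan-1-ol and lithium acetylide ethylenediamine complex by acetylide alkylation.
- Ring order: there is one ring only, and it is closed in step 4.

Key step: step 4

Remark on the chemistry: the target has no stereocentre and no double bond, so no stereochemical control is needed; the C12 alkynol from step 1 is prepared once and divided between steps 2 and 3.

**Route**

Step 1
Reactants: 1 10-bromodecan-1-ol; 2 lithium acetylide ethylenediamine complex
Product: 5 dodec-11-yn-1-ol, via lithium 10-bromodecan-1-olate 3 (not isolated), via lithium dodec-11-yn-1-olate 4 (not isolated)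
Conditions: LiC≡CH·H2NCH2CH2NH2 (3 equiv), DMSO, 0 °C → rt; then H2O
Reagents that add atoms: lithium acetylide ethylenediamine complex, [Li]C#C.NCCN
Why: Acetylide alkylation (SN2 at the primary bromide in DMSO): the first equivalent of reagent is spent on the hydroxyl group, and the excess acetylide carbon should outrun the lithium alkoxide as nucleophile, so C-alkylation should dominate; no stereocentre is formed.

Step 2
Reactants: 5 dodec-11-yn-1-ol (the portion set aside for oxidation)
Product: 6 dodec-11-ynoic acid
Conditions: CrO3, H2SO4, H2O, acetone, 0 °C → rt
Reagents that add atoms: water, O
Why: Jones oxidation should take the primary alcohol through the aldehyde and its hydrate to the carboxylic acid, and an unactivated terminal alkyne is neither oxidised nor hydrated under these cold aqueous acetone conditions; no stereocentre is formed.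

Step 3
Reactants: 6 dodec-11-ynoic acid; 5 dodec-11-yn-1-ol
Product: 8 dodec-11-yn-1-yl dodec-11-ynoate, via O-acylisourea 7 (not isolated)
Conditions: DCC (1.1 equiv), 4-(dimethylamino)pyridine (cat.), CH2Cl2, 0 °C → rt
Reagents that add atoms: none
Why: Steglich esterification: DCC activates acid 6 as the O-acylisourea 7, 4-(dimethylamino)pyridine relays the acyl group to the primary alcohol 5 faster than the N-acylurea rearrangement, and the neutral conditions leave both terminal alkynes untouched.

Step 4
Reactants: 8 dodec-11-yn-1-yl dodec-11-ynoate
Product: 9 tetracosa-11,13-diyn-24-olide
Conditions: Cu(OAc)2 (10 equiv), pyridine, 60 °C; 8 in pyridine/Et2O added by syringe pump over several hours (final concentration about 2 mM), then brief further heating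
Reagents that add atoms: none
Why: Eglinton (Glaser-type) oxidative homocoupling: pyridine and acetate remove the two acetylenic protons of 8 as the alkyne ends bind copper, and within an acetylide-bridged aggregate two divalent copper centres each accept one electron while the sp carbons C12 and C13 join, which should give the conjugated 1,3-diyne together with CuOAc and acetic acid. The closest known reaction type is the Cu(OAc)2/pyridine cyclisation of α,ω-diyne esters to large-ring diyne lactones under high dilution. The single 25-membered ring closes by end-to-end union of the two chain termini, both alkyne units becoming ring members, and a ring of this size takes up the linear four-carbon C11–C14 rod without angle or transannular strain. No stereocentre is formed, so no stereocontrol is required. The selectivity that matters is ring closure against intermolecular coupling to linear and cyclic oligomers, and it is secured by syringe-pump addition of 8 into a large excess of Cu(OAc)2, which keeps the stationary concentration of uncoupled diyne very low, and by the flexible 21-atom chain between the alkyne units (nine CH2, the C(=O)O group, ten CH2) that lets the two ends meet. Both ends are the same kind of alkyne, so homo- against hetero-coupling does not arise, and the ester is inert to Cu(OAc)2 in pyridine.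

Step 5
Reactants: 9 tetracosa-11,13-diyn-24-olide
Product: 10 24-tetracosanolide
Conditions: H2 (1–3 atm), 10% Pd/C, EtOAc, rt
Reagents that add atoms: none
Why: Heterogeneous catalytic hydrogenation over Pd/C should add four equivalents of H2 to the conjugated diyne and saturate the chain fully, while the aliphatic lactone has no benzylic or allylic C–O bond and is not hydrogenolysed; the target has no stereocentre to set.

**Compound list**

1 | 10-bromodecan-1-ol | OCCCCCCCCCCBr | starting material
2 | lithium acetylide ethylenediamine complex, LiC≡CH·H2NCH2CH2NH2 | [Li]C#C.NCCN | starting material
3 | lithium 10-bromodecan-1-olate | [Li+].[O-]CCCCCCCCCCBr | intermediate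
4 | lithium dodec-11-yn-1-olate | [Li+].[O-]CCCCCCCCCCC#C | intermediate
5 | dodec-11-yn-1-ol | OCCCCCCCCCCC#C | intermediate
6 | dodec-11-ynoic acid | C#CCCCCCCCCCC(=O)O | intermediate
7 | N,N'-dicyclohexyl-O-(dodec-11-ynoyl)isourea | C#CCCCCCCCCCC(=O)OC(=NC1CCCCC1)NC1CCCCC1 | intermediate
8 | dodec-11-yn-1-yl dodec-11-ynoate | C#CCCCCCCCCCC(=O)OCCCCCCCCCCC#C | intermediate
9 | tetracosa-11,13-diyn-24-olide (1-oxacyclopentacosa-12,14-diyn-2-one) | O=C1CCCCCCCCCC#CC#CCCCCCCCCCCO1 | intermediate
10 | 24-tetracosanolide (oxacyclopentacosan-2-one) | O=C1CCCCCCCCCCCCCCCCCCCCCCCO1 | target

**Step count**

Total steps: 5. Longest linear sequence: 5 steps (1 → 5 → 6 → 8 → 9 → 10).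

**Steps most likely to fail, with fallbacks**

Step 4. The risk is that intermolecular coupling overtakes ring closure, so that material drains into open-chain and cyclic dimers and oligomers, or that the coupling stalls before both ends have reacted. The fallback makes the C12–C13 bond intermolecularly and closes the ring at the ester instead. It sets out from 5 and 6. Bromination of the alkyne terminus of 5 (N-bromosuccinimide, cat. AgNO3, acetone) would give 12-bromododec-11-yn-1-ol F1. Cadiot–Chodkiewicz coupling of F1 with acid 6 (cat. CuCl, NH2OH·HCl, aqueous EtNH2, MeOH) would give 24-hydroxytetracosa-11,13-diynoic acid F2. Yamaguchi macrolactonisation (2,4,6-trichlorobenzoyl chloride, Et3N, THF, then slow addition to 4-(dimethylamino)pyridine in toluene at reflux) would pass through the mixed anhydride 24-hydroxytetracosa-11,13-diynoic 2,4,6-trichlorobenzoic anhydride F3 and close the same 25-membered diyne lactone, coming back to the route at 9.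

Step 1. The risk is O-alkylation by the lithium alkoxide and base-induced elimination of HBr competing with C-alkylation, made worse if the alkoxide is poorly soluble. The fallback masks the hydroxyl group first and sets out from 1. Dihydropyran with pyridinium p-toluenesulfonate in CH2Cl2 would give 2-[(10-bromodecyl)oxy]oxane F4. Alkylation with LiC≡CH·H2NCH2CH2NH2 in DMSO would give 2-(dodec-11-yn-1-yloxy)oxane F5. Acetal exchange (TsOH, MeOH) would release the alcohol and come back to the route at 5.

Step 2. The risk is trapping of the intermediate aldehyde by unreacted alcohol as a hemiacetal that is oxidised on to the dimeric ester, along with incomplete oxidation or acid-promoted hydration of the alkyne. That dimeric ester has the constitution of 8, but the process is not controllable enough to serve as a route. The fallback separates the two oxidation levels and sets out from 5. Oxidation with 2,2,6,6-tetramethylpiperidin-1-oxyl (cat.) and PhI(OAc)2 in CH2Cl2 would give dodec-11-ynal F6. Pinnick oxidation (NaClO2, NaH2PO4, 2-methylbut-2-ene, tBuOH/H2O) would then give the acid and come back to the route at 6.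

**Further compounds**

F1 | step 4 | 12-bromododec-11-yn-1-ol | OCCCCCCCCCCC#CBr
F2 | step 4 | 24-hydroxytetracosa-11,13-diynoic acid | OCCCCCCCCCCC#CC#CCCCCCCCCCC(=O)O
F3 | step 4 | 24-hydroxytetracosa-11,13-diynoic 2,4,6-trichlorobenzoic anhydride | OCCCCCCCCCCC#CC#CCCCCCCCCCC(=O)OC(=O)c1c(Cl)cc(Cl)cc1Cl
F4 | step 1 | 2-[(10-bromodecyl)oxy]oxane (racemic) | BrCCCCCCCCCCOC1CCCCO1
F5 | step 1 | 2-(dodec-11-yn-1-yloxy)oxane (racemic) | C#CCCCCCCCCCCOC1CCCCO1
F6 | step 2 | dodec-11-ynal | C#CCCCCCCCCCC=O
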